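**Plan**

- Retrosynthesis: the galloyl C(=O)–O5 bond and all benzyl and silyl groups are cut last. Ring A is then removed whole by cutting C8–C8a, C7–C8, C5–C6 and C4a–C5, which leaves a dihydropyranyl diazomethyl ketone and (triisopropylsilyloxy)ethyne.
- The diazoketone is traced back through the methyl ketone, Weinreb amide and enol triflate to a δ-lactone. Its C8a carbon comes from CO (hydroformylation) and its C2–C3 bond from allylboration of 3,4-bis(benzyloxy)benzaldehyde.
- Enabling feature: ring A is a resorcinol fused to ring C at C4a–C8a, with O5 acylated and O7 free. In a vinylketene/siloxyalkyne benzannulation the ketene oxygen becomes the free O5–H and the alkyne oxygen the silylated O7, so the two oxygens arrive differentiated.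
- Forward order: C2–C3 bond (step 2), ring C as lactol and lactone (steps 3–4), C8a acyl group and diazo carbon (steps 5–8), ring A (step 10), gallate and deprotection (steps 11–13). The catechol and galloyl rings are bought.
- Stereochemistry: C2 (R) and C3 (S) are both set in step 2. The E-γ-silyloxyallylboronate gives the anti adduct, and the chiral phosphoric acid fixes the aldehyde face. Neither centre is touched afterwards.

Key step: step 10

Assumption: compounds 1, 3, 12, 13 and 21 are bought; the phosphoric acid antipode in step 2 is the one that directs the boronate to the Si face of aldehyde 3, expected to be (S)-TRIP by analogy with simple allylboronates, and the sense is to be confirmed on 4 by Mosher ester analysis.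

Abbreviations: Ar = 3,4-bis(benzyloxy)phenyl; TBS = tert-butyldimethylsilyl; TIPS = triisopropylsilyl; pin = pinacolato.

**Route**

Step 1
Reactants: 1 (E)-3-(TBS-oxy)prop-1-enylboronic acid pinacol ester
Product: 2 (E)-3-(TBS-oxy)prop-2-enylboronic acid pinacol ester
Conditions: [Ir(cod)(PPh2Me)2]PF6 (2 mol %, activated with H2), THF, rt
Reagents that add atoms: none
Why: Cationic iridium hydride catalysed olefin transposition (1,3-hydrogen shift) moves the double bond next to oxygen and should give the E silyl enol ether allylboronate, the geometry that later encodes the 2,3-trans relationship.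

Step 2
Reactants: 3 3,4-bis(benzyloxy)benzaldehyde; 2 (E)-3-(TBS-oxy)prop-2-enylboronic acid pinacol ester
Product: 4 (1R,2S)-1-Ar-2-(TBS-oxy)but-3-en-1-ol
Conditions: (S)-TRIP (5 mol %), 4 Å MS, toluene, −40 °C; aq NaHCO3 work-up
Reagents that add atoms: none
Why: Chiral phosphoric acid catalysed allylboration through a closed chair transition state, in which the equatorial E-γ-silyloxy group gives the anti adduct and the catalyst-directed Si-face attack sets the carbinol carbon as R and thereby the silyloxy carbon as S (flavan C2 and C3).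

Step 3
Reactants: 4 (1R,2S)-1-Ar-2-(TBS-oxy)but-3-en-1-ol
Product: 5 (5S,6R)-6-Ar-5-(TBS-oxy)tetrahydro-2H-pyran-2-ol (anomeric mixture)
Conditions: Rh(acac)(CO)2 (1 mol %), Xantphos (2 mol %), CO/H2 (1:1, 5 bar), toluene, 60 °C
Reagents that add atoms: carbon monoxide, [C-]#[O+]
Why: Linear-selective rhodium hydroformylation of the terminal alkene gives the δ-hydroxy aldehyde, which should close spontaneously to the six-membered lactol through the benzylic hydroxyl, forming ring C with an anomeric centre that is left uncontrolled and erased in step 4.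

Step 4
Reactants: 5 (5S,6R)-6-Ar-5-(TBS-oxy)tetrahydro-2H-pyran-2-ol
Product: 6 (5S,6R)-6-Ar-5-(TBS-oxy)tetrahydro-2H-pyran-2-one
Conditions: TPAP (5 mol %), NMO, 4 Å MS, CH2Cl2, rt
Reagents that add atoms: none
Why: Ley–Griffith oxidation converts the lactol into the δ-lactone under neutral conditions that leave benzyl ethers, the silyl ether and both stereocentres untouched.

Step 5
Reactants: 6 (5S,6R)-6-Ar-5-(TBS-oxy)tetrahydro-2H-pyran-2-one
Product: 7 (2R,3S)-2-Ar-3-(TBS-oxy)-3,4-dihydro-2H-pyran-6-yl trifluoromethanesulfonate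
Conditions: KHMDS, PhNTf2, THF/DMPU, −78 °C; cold work-up, Et3N-deactivated silica, used at once
Reagents that add atoms: N-phenylbis(trifluoromethanesulfonimide), O=S(=O)(N(c1ccccc1)S(=O)(=O)C(F)(F)F)C(F)(F)F
Why: The kinetic potassium enolate of the lactone is O-sulfonylated to the cyclic ketene acetal triflate, the standard activation of lactones for palladium coupling, and neither stereocentre is α to the carbonyl.

Step 6
Reactants: 7 (2R,3S)-2-Ar-3-(TBS-oxy)-3,4-dihydro-2H-pyran-6-yl trifluoromethanesulfonate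
Product: 8 (2R,3S)-2-Ar-3-(TBS-oxy)-N-methoxy-N-methyl-3,4-dihydro-2H-pyran-6-carboxamide
Conditions: Pd(OAc)2 (5 mol %), Xantphos, CO (1 atm), MeNHOMe·HCl, Et3N, DMF, rt to 40 °C
Reagents that add atoms: carbon monoxide, [C-]#[O+]; N,O-dimethylhydroxylamine hydrochloride, CNOC.Cl
Why: Palladium-catalysed aminocarbonylation of the alkenyl triflate (oxidative addition, CO insertion, aminolysis of the acylpalladium) installs the carbonyl carbon on C8a directly at the Weinreb amide level.

Step 7
Reactants: 8 (2R,3S)-2-Ar-3-(TBS-oxy)-N-methoxy-N-methyl-3,4-dihydro-2H-pyran-6-carboxamide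
Product: 9 1-[(2R,3S)-2-Ar-3-(TBS-oxy)-3,4-dihydro-2H-pyran-6-yl]ethanone
Conditions: MeMgBr, THF, −20 to 0 °C; aq NH4Cl
Reagents that add atoms: methylmagnesium bromide, C[Mg]Br
Why: Weinreb ketone synthesis, in which the chelated tetrahedral intermediate stops the Grignard addition at the methyl ketone.

Step 8
Reactants: 9 1-[(2R,3S)-2-Ar-3-(TBS-oxy)-3,4-dihydro-2H-pyran-6-yl]ethanone
Product: 11 1-[(2R,3S)-2-Ar-3-(TBS-oxy)-3,4-dihydro-2H-pyran-6-yl]-2-diazoethanone, via trifluoroacetyl diketone 10 (not isolated)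
Conditions: LiHMDS, THF, −78 °C; CF3CO2CH2CF3, −78 °C; buffered work-up; then 4-acetamidobenzenesulfonyl azide, Et3N, H2O (1 equiv), MeCN, rt
Reagents that add atoms: 4-acetamidobenzenesulfonyl azide, CC(=O)Nc1ccc(cc1)S(=O)(=O)N=[N+]=[N-]
Why: Detrifluoroacetylative diazo transfer, in which the kinetic α′-enolate of the methyl enone (formed at −78 °C in preference to γ-deprotonation at C4) is trifluoroacetylated, the sulfonyl azide transfers N2 and the trifluoroacetyl group leaves on the sulfonamide, so that diazomethane and its dipolar addition to the enone are avoided.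

Step 9
Reactants: 12 ethynylmagnesium bromide; 13 triisopropylsilyl trifluoromethanesulfonate
Product: 15 (triisopropylsilyloxy)ethyne, via bromomagnesium ethynolate 14 (not isolated)
Conditions: t-BuOOH (anhydrous, decane), LiHMDS, THF, −78 °C; add 12, −78 to 0 °C; then 13, −78 to 0 °C; pentane/aq NaHCO3 work-up
Reagents that add atoms: tert-butyl hydroperoxide, CC(C)(C)OO
Why: Oxenoid oxidation of the metal acetylide by lithium tert-butyl peroxide gives the ynolate, and the bulky silyl triflate should capture it on oxygen (ynolate O-silylation as used for 1-siloxy-1-alkynes) to give the siloxyalkyne.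

Step 10
Reactants: 11 1-[(2R,3S)-2-Ar-3-(TBS-oxy)-3,4-dihydro-2H-pyran-6-yl]-2-diazoethanone; 15 (triisopropylsilyloxy)ethyne
Product: 20 (2R,3S)-2-Ar-3-(TBS-oxy)-7-(TIPS-oxy)chroman-5-ol, via vinylketene 16 (not isolated), via cyclobutenone 17 (not isolated), via dienylketene 18 (not isolated), via cyclohexadienone 19 (not isolated)
Conditions: 15 (2–3 equiv), hν (Pyrex-filtered medium-pressure Hg lamp, >290 nm), degassed ClCH2CH2Cl, rt; then 80 °C in the dark
Reagents that add atoms: none
Why: Light expels N2 and the dihydropyranyl carbon migrates (photo-Wolff rearrangement, forming C8–C8a) to give vinylketene 16, to which the polarised siloxyalkyne adds in a [2+2] cycloaddition, its nucleophilic CH carbon bonding to the ketene carbonyl carbon (C5–C6) and its oxygen-bearing carbon to the ketene α-carbon (C7–C8), to give cyclobutenone 17. 4π electrocyclic opening of 17 (reversible, so the isomer with ketene and dihydropyranyl cis is funnelled onward) gives dienylketene 18, which closes ring A by 6π electrocyclisation of C4a onto the ketene carbon (C4a–C5) to dienone 19, and tautomerisation should deliver phenol 20. The closest known reaction type is the photochemical Danheiser benzannulation of α′-diazo enones, 2-furyl and cycloalkenyl diazomethyl ketones among them, with triisopropylsiloxyalkynes to give resorcinol monosilyl ethers. No stereocentre survives into the product, since the sp3 carbons of 17 and 19 are erased, and C2 and C3 are remote from every bond change in a neutral medium. The step needs a single regiochemical outcome, silyloxy meta to the new hydroxyl, which the ynol ether polarisation secures, so the ketene oxygen emerges as the free O5–H and the alkyne oxygen as silylated O7, while excess alkyne suppresses ketene dimerisation and acylation of the product phenol.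

Step 11
Reactants: 20 (2R,3S)-2-Ar-3-(TBS-oxy)-7-(TIPS-oxy)chroman-5-ol; 21 3,4,5-tris(benzyloxy)benzoic acid
Product: 22 (2R,3S)-2-Ar-3-(TBS-oxy)-7-(TIPS-oxy)chroman-5-yl 3,4,5-tris(benzyloxy)benzoate
Conditions: DCC, DMAP (cat.), CH2Cl2, 0 °C to rt
Reagents that add atoms: none
Why: Steglich esterification acylates the only free hydroxyl in the molecule, the C5 phenol, so no regiochemical question arises.

Step 12
Reactants: 22 (2R,3S)-2-Ar-3-(TBS-oxy)-7-(TIPS-oxy)chroman-5-yl 3,4,5-tris(benzyloxy)benzoate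
Product: 23 (2R,3S)-2-Ar-3,7-dihydroxychroman-5-yl 3,4,5-tris(benzyloxy)benzoate
Conditions: TBAF/AcOH (1:1, excess), THF, 0 °C to rt
Reagents that add atoms: none
Why: Acetic acid buffered fluoride should cleave the aryl TIPS ether and the secondary TBS ether through Si–F bond formation while keeping the medium non-basic, so that the aryl gallate is neither cleaved nor transferred.

Step 13
Reactants: 23 (2R,3S)-2-Ar-3,7-dihydroxychroman-5-yl 3,4,5-tris(benzyloxy)benzoate
Product: 24 (+)-catechin 5-O-gallate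
Conditions: H2 (1 atm), Pd(OH)2/C, THF/MeOH, rt
Reagents that add atoms: none
Why: Catalytic hydrogenolysis removes all five benzyl ethers in one neutral operation that should leave the aryl ester and, at ambient pressure, the benzylic C2–O1 ring bond intact.

**Compound list**

1 | (E)-tert-butyldimethyl{[3-(4,4,5,5-tetramethyl-1,3,2-dioxaborolan-2-yl)prop-2-en-1-yl]oxy}silane | CC(C)(C)[Si](C)(C)OC/C=C/B1OC(C)(C)C(C)(C)O1 | starting material
2 | (E)-tert-butyldimethyl{[3-(4,4,5,5-tetramethyl-1,3,2-dioxaborolan-2-yl)prop-1-en-1-yl]oxy}silane | CC(C)(C)[Si](C)(C)O/C=C/CB1OC(C)(C)C(C)(C)O1 | intermediate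
3 | 3,4-bis(benzyloxy)benzaldehyde | O=Cc1ccc(OCc2ccccc2)c(OCc2ccccc2)c1 | starting material
4 | (1R,2S)-1-[3,4-bis(benzyloxy)phenyl]-2-[(tert-butyldimethylsilyl)oxy]but-3-en-1-ol | C=C[C@H](O[Si](C)(C)C(C)(C)C)[C@H](O)c1ccc(OCc2ccccc2)c(OCc2ccccc2)c1 | intermediate
5 | (5S,6R)-6-[3,4-bis(benzyloxy)phenyl]-5-[(tert-butyldimethylsilyl)oxy]tetrahydro-2H-pyran-2-ol, both anomers | OC1CC[C@H](O[Si](C)(C)C(C)(C)C)[C@@H](c2ccc(OCc3ccccc3)c(OCc3ccccc3)c2)O1 | intermediate
6 | (5S,6R)-6-[3,4-bis(benzyloxy)phenyl]-5-[(tert-butyldimethylsilyl)oxy]tetrahydro-2H-pyran-2-one | O=C1CC[C@H](O[Si](C)(C)C(C)(C)C)[C@@H](c2ccc(OCc3ccccc3)c(OCc3ccccc3)c2)O1 | intermediate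
7 | (2R,3S)-2-[3,4-bis(benzyloxy)phenyl]-3-[(tert-butyldimethylsilyl)oxy]-3,4-dihydro-2H-pyran-6-yl trifluoromethanesulfonate | FC(F)(F)S(=O)(=O)OC1=CC[C@H](O[Si](C)(C)C(C)(C)C)[C@@H](c2ccc(OCc3ccccc3)c(OCc3ccccc3)c2)O1 | intermediate
8 | (2R,3S)-2-[3,4-bis(benzyloxy)phenyl]-3-[(tert-butyldimethylsilyl)oxy]-N-methoxy-N-methyl-3,4-dihydro-2H-pyran-6-carboxamide | CON(C)C(=O)C1=CC[C@H](O[Si](C)(C)C(C)(C)C)[C@@H](c2ccc(OCc3ccccc3)c(OCc3ccccc3)c2)O1 | intermediate
9 | 1-[(2R,3S)-2-[3,4-bis(benzyloxy)phenyl]-3-[(tert-butyldimethylsilyl)oxy]-3,4-dihydro-2H-pyran-6-yl]ethanone | CC(=O)C1=CC[C@H](O[Si](C)(C)C(C)(C)C)[C@@H](c2ccc(OCc3ccccc3)c(OCc3ccccc3)c2)O1 | intermediate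
10 | 1-[(2R,3S)-2-[3,4-bis(benzyloxy)phenyl]-3-[(tert-butyldimethylsilyl)oxy]-3,4-dihydro-2H-pyran-6-yl]-4,4,4-trifluorobutane-1,3-dione (formed in the flask, carried on crude) | FC(F)(F)C(=O)CC(=O)C1=CC[C@H](O[Si](C)(C)C(C)(C)C)[C@@H](c2ccc(OCc3ccccc3)c(OCc3ccccc3)c2)O1 | intermediate
11 | 1-[(2R,3S)-2-[3,4-bis(benzyloxy)phenyl]-3-[(tert-butyldimethylsilyl)oxy]-3,4-dihydro-2H-pyran-6-yl]-2-diazoethanone | [N-]=[N+]=CC(=O)C1=CC[C@H](O[Si](C)(C)C(C)(C)C)[C@@H](c2ccc(OCc3ccccc3)c(OCc3ccccc3)c2)O1 | intermediate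
12 | ethynylmagnesium bromide | C#C[Mg]Br | starting material
13 | triisopropylsilyl trifluoromethanesulfonate | CC(C)[Si](OS(=O)(=O)C(F)(F)F)(C(C)C)C(C)C | starting material
14 | bromomagnesium ethynolate (formed in the flask) | C#CO[Mg]Br | intermediate
15 | (triisopropylsilyloxy)ethyne | C#CO[Si](C(C)C)(C(C)C)C(C)C | intermediate
16 | vinylketene: 2-[(2R,3S)-2-[3,4-bis(benzyloxy)phenyl]-3-[(tert-butyldimethylsilyl)oxy]-3,4-dihydro-2H-pyran-6-yl]ethenone (formed in the flask) | O=C=CC1=CC[C@H](O[Si](C)(C)C(C)(C)C)[C@@H](c2ccc(OCc3ccccc3)c(OCc3ccccc3)c2)O1 | intermediate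
17 | cyclobutenone: 4-[(2R,3S)-2-[3,4-bis(benzyloxy)phenyl]-3-[(tert-butyldimethylsilyl)oxy]-3,4-dihydro-2H-pyran-6-yl]-3-[(triisopropylsilyl)oxy]cyclobut-2-en-1-one, both epimers at the ring sp3 carbon (formed in the flask) | O=C1C=C(O[Si](C(C)C)(C(C)C)C(C)C)C1C2=CC[C@H](O[Si](C)(C)C(C)(C)C)[C@@H](c3ccc(OCc4ccccc4)c(OCc4ccccc4)c3)O2 | intermediate
18 | dienylketene: 4-[(2R,3S)-2-[3,4-bis(benzyloxy)phenyl]-3-[(tert-butyldimethylsilyl)oxy]-3,4-dihydro-2H-pyran-6-yl]-3-[(triisopropylsilyl)oxy]buta-1,3-dien-1-one, ketene and dihydropyranyl cis on the C3=C4 bond (formed in the flask) | O=C=C/C(O[Si](C(C)C)(C(C)C)C(C)C)=C\C1=CC[C@H](O[Si](C)(C)C(C)(C)C)[C@@H](c2ccc(OCc3ccccc3)c(OCc3ccccc3)c2)O1 | intermediate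
19 | cyclohexadienone: (2R,3S)-2-[3,4-bis(benzyloxy)phenyl]-3-[(tert-butyldimethylsilyl)oxy]-7-[(triisopropylsilyl)oxy]-2,3,4,4a-tetrahydro-5H-chromen-5-one, C4a unassigned (formed in the flask) | O=C1C=C(O[Si](C(C)C)(C(C)C)C(C)C)C=C2C1C[C@H](O[Si](C)(C)C(C)(C)C)[C@@H](c3ccc(OCc4ccccc4)c(OCc4ccccc4)c3)O2 | intermediate
20 | (2R,3S)-2-[3,4-bis(benzyloxy)phenyl]-3-[(tert-butyldimethylsilyl)oxy]-7-[(triisopropylsilyl)oxy]chroman-5-ol | Oc1cc(O[Si](C(C)C)(C(C)C)C(C)C)cc2c1C[C@H](O[Si](C)(C)C(C)(C)C)[C@@H](c3ccc(OCc4ccccc4)c(OCc4ccccc4)c3)O2 | intermediate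
21 | 3,4,5-tris(benzyloxy)benzoic acid | OC(=O)c1cc(OCc2ccccc2)c(OCc2ccccc2)c(OCc2ccccc2)c1 | starting material
22 | (2R,3S)-2-[3,4-bis(benzyloxy)phenyl]-3-[(tert-butyldimethylsilyl)oxy]-7-[(triisopropylsilyl)oxy]chroman-5-yl 3,4,5-tris(benzyloxy)benzoate | O=C(Oc1cc(O[Si](C(C)C)(C(C)C)C(C)C)cc2c1C[C@H](O[Si](C)(C)C(C)(C)C)[C@@H](c3ccc(OCc4ccccc4)c(OCc4ccccc4)c3)O2)c5cc(OCc6ccccc6)c(OCc6ccccc6)c(OCc6ccccc6)c5 | intermediate
23 | (2R,3S)-2-[3,4-bis(benzyloxy)phenyl]-3,7-dihydroxychroman-5-yl 3,4,5-tris(benzyloxy)benzoate | O=C(Oc1cc(O)cc2c1C[C@H](O)[C@@H](c3ccc(OCc4ccccc4)c(OCc4ccccc4)c3)O2)c5cc(OCc6ccccc6)c(OCc6ccccc6)c(OCc6ccccc6)c5 | intermediate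
24 | (+)-catechin 5-O-gallate, (2R,3S)-2-(3,4-dihydroxyphenyl)-3,7-dihydroxychroman-5-yl 3,4,5-trihydroxybenzoate | O=C(Oc1cc(O)cc2c1C[C@H](O)[C@@H](c1ccc(O)c(O)c1)O2)c1cc(O)c(O)c(O)c1 | target

**Step count and risks**

Total step count: 13 (12 in the main line, 1 for the siloxyalkyne).
Longest linear sequence: 12 steps (1 → 2 → 4 → 5 → 6 → 7 → 8 → 9 → 11 → 20 → 22 → 23 → 24; steps 1–8 and 10–13).

Steps most likely to fail:

1. Step 9. The parent ynolate carries no substituent on carbon, so silylation may occur at carbon and give the silylketene instead of the ynol ether, and oxidation of the alkynyl Grignard may be incomplete. The fallback blocks the carbon terminus and sets out from 13. Lithium (trimethylsilyl)acetylide (trimethylsilylacetylene, n-BuLi, THF, −78 °C) would be oxidised with lithium tert-butyl peroxide and the resulting ynolate silylated with 13 to give (triisopropylsilyloxy)(trimethylsilyl)ethyne F1. Selective cleavage of the alkynyl C–Si bond (K2CO3, MeOH, 0 °C, short contact) would return to 15.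

2. Step 10. The excited diazoketone may follow carbene pathways other than the Wolff shift, the aryl ethers and the phenolic product may absorb light and degrade, and the ketene may dimerise before it meets the alkyne. The fallback generates the same ketene thermally in the dark and sets out from 11. Silver benzoate catalysed Wolff rearrangement in THF/H2O with Et3N (Arndt–Eistert homologation) would give 2-[(2R,3S)-2-Ar-3-(TBS-oxy)-3,4-dihydro-2H-pyran-6-yl]acetic acid F2, handled as its triethylammonium salt. Neutral activation with 1-chloro-N,N,2-trimethylpropenylamine would give the acid chloride F3. Slow addition of F3 to Et3N and 15 in toluene at 80 °C would form vinylketene 16 by dehydrochlorination, and the same [2+2], 4π opening and 6π closure sequence would come back to 20.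

3. Step 5. The ketene acetal triflate may hydrolyse or ring-open during work-up, or enolate sulfonylation may be incomplete, so that little material reaches the carbonylation. The fallback avoids the triflate and the palladium step and sets out from 6. Single addition of 1-ethoxyvinyllithium (ethyl vinyl ether, t-BuLi, THF, −78 °C) to the lactone would give (5S,6R)-6-Ar-5-(TBS-oxy)-2-(1-ethoxyvinyl)tetrahydro-2H-pyran-2-ol F4. Dehydration (MsCl, Et3N, CH2Cl2, 0 °C) can only eliminate into the ring and would give (2R,3S)-2-Ar-3-(TBS-oxy)-6-(1-ethoxyvinyl)-3,4-dihydro-2H-pyran F5. Mild hydrolysis of the acyclic enol ether (oxalic acid on wet silica, CH2Cl2) would give methyl ketone 9, whose ring enol ether is protected from further hydrolysis by conjugation with the acetyl group.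

**Further compounds**

F1 | step 9 | (triisopropylsilyloxy)(trimethylsilyl)ethyne | C[Si](C)(C)C#CO[Si](C(C)C)(C(C)C)C(C)C
F2 | step 10 | 2-[(2R,3S)-2-[3,4-bis(benzyloxy)phenyl]-3-[(tert-butyldimethylsilyl)oxy]-3,4-dihydro-2H-pyran-6-yl]acetic acid | OC(=O)CC1=CC[C@H](O[Si](C)(C)C(C)(C)C)[C@@H](c2ccc(OCc3ccccc3)c(OCc3ccccc3)c2)O1
F3 | step 10 | 2-[(2R,3S)-2-[3,4-bis(benzyloxy)phenyl]-3-[(tert-butyldimethylsilyl)oxy]-3,4-dihydro-2H-pyran-6-yl]acetyl chloride | ClC(=O)CC1=CC[C@H](O[Si](C)(C)C(C)(C)C)[C@@H](c2ccc(OCc3ccccc3)c(OCc3ccccc3)c2)O1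
F4 | step 5 | (5S,6R)-6-[3,4-bis(benzyloxy)phenyl]-5-[(tert-butyldimethylsilyl)oxy]-2-(1-ethoxyvinyl)tetrahydro-2H-pyran-2-ol | CCOC(=C)C1(O)CC[C@H](O[Si](C)(C)C(C)(C)C)[C@@H](c2ccc(OCc3ccccc3)c(OCc3ccccc3)c2)O1
F5 | step 5 | (2R,3S)-2-[3,4-bis(benzyloxy)phenyl]-3-[(tert-butyldimethylsilyl)oxy]-6-(1-ethoxyvinyl)-3,4-dihydro-2H-pyran | CCOC(=C)C1=CC[C@H](O[Si](C)(C)C(C)(C)C)[C@@H](c2ccc(OCc3ccccc3)c(OCc3ccccc3)c2)O1
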